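**Plan**
- Retrosynthetic cuts, in order: C5'–Br on ring B (ortho to O6'–H); O6'–H back to O6'–SO2CH3 and O1–CH3 back to O1–H; then C2–Br, C4–Br, C2'–Br and C4'–Br in a single cut; last the O6'–S bond, which leaves symmetric 2,2'-oxydiphenol.
- Forward order: no ring is built, the diaryl ether is bought intact. It is mono-mesylated, tetrabrominated in one flask, O-methylated on ring A, de-mesylated and brominated once more on ring B.
- Enabling feature: ring A (C1 oxygen, C6 O-aryl) carries Br at C2 and C4, ortho and para to a free O1. Ring B (C1' O-aryl, C6' oxygen) carries Br at C2' and C4', ortho and para to the ether oxygen, with C3' (para to O6') unsubstituted; only a sulfonyl-masked O6' allows this.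
- Stereochemistry: the target has no stereocentre and no double-bond geometry; only regiochemistry has to be controlled.

Key step: step 2

Remark: 2,2'-oxydiphenol 1 is taken to be a purchasable bis-phenol; locants follow the target, ring A being the anisole ring (C1 OMe, C6 O-aryl) and ring B the phenol ring (C1' O-aryl, C6' OH).

**Step 1**
Reactants: 1 2,2'-oxydiphenol; 2 methanesulfonyl chloride
Product: 3 2-(2-hydroxyphenoxy)phenyl methanesulfonate
Conditions: MsCl (0.9 equiv, slow addition), Et3N (1.0 equiv), CH2Cl2, −20 → 0 °C; unchanged 1 recycled
Reagents that add atoms: methanesulfonyl chloride, CS(=O)(=O)Cl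
Why: Base-mediated O-sulfonylation of a phenol, run as a statistical desymmetrization with substoichiometric sulfonyl chloride in the cold, should give mainly the mono-mesylate, which is separable by chromatography from recovered diol and from the bis-mesylate.

**Step 2**
Reactants: 3 2-(2-hydroxyphenoxy)phenyl methanesulfonate; 4 bromine; 5 trifluoroacetic anhydride
Product: 9 3,5-dibromo-2-(3,5-dibromo-2-hydroxyphenoxy)phenyl methanesulfonate, via ring A dibromide 6 (not isolated), via ring A trifluoroacetate 7 (not isolated), via tetrabromo trifluoroacetate 8 (not isolated)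
Conditions: Br2 (2.05 equiv), ClCH2CH2Cl, 0 °C; (CF3CO)2O (3 equiv), rt → 40 °C; Br2 (2.2 equiv), FeBr3 (20 mol %), 50 °C; then aq NaHSO3, MeOH/aq NaHCO3, rt
Reagents that add atoms: bromine, BrBr
Why: All four C–Br bonds form by electrophilic aromatic substitution through arenium ions, the closest known reactions being the catalyst-free ortho/para dibromination of phenols and the FeBr3-catalysed ortho/para bromination of diaryl ethers. The free O1–H makes ring A by far the more nucleophilic ring, so the first two equivalents of bromine should enter para and ortho to O1 (C4, C2) and give 6 while the mesylated ring B is left alone. Trifluoroacetic anhydride then turns O1 into an electron-poor ester (7), so that the remaining ring A positions C3 and C5, meta to O1 and already flanked by bromine, become less reactive than ring B and no bromodienone can arise from the phenol. On ring B the sulfonylated O6' is a poor donor, so the diaryl ether oxygen directs the catalysed bromination to its para and ortho carbons (C4', then C2') and leaves C3' and C5' as C–H, giving 8. Mild methanolysis in the bicarbonate work-up should strip only the trifluoroacetyl group and return the ring A phenol of 9 with the mesylate intact. No ring is closed and no stereocentre arises; the selectivity needed is ring order and site choice, and it rests on the free versus masked oxygens, the transient cap and the limited amount of bromine.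

**Step 3**
Reactants: 9 3,5-dibromo-2-(3,5-dibromo-2-hydroxyphenoxy)phenyl methanesulfonate; 10 iodomethane
Product: 11 3,5-dibromo-2-(3,5-dibromo-2-methoxyphenoxy)phenyl methanesulfonate
Conditions: MeI (3 equiv), K2CO3 (1.5 equiv), acetone, rt → 40 °C
Reagents that add atoms: iodomethane, CI
Why: Williamson O-methylation of the acidic, doubly ortho-substituted ring A phenoxide; carbonate in acetone near room temperature should leave the aryl mesylate and the aryl bromides untouched, and excess iodomethane should outpace any sulfonyl transfer between the two oxygens.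

**Step 4**
Reactants: 11 3,5-dibromo-2-(3,5-dibromo-2-methoxyphenoxy)phenyl methanesulfonate
Product: 12 3,5-dibromo-2-(3,5-dibromo-2-methoxyphenoxy)phenol
Conditions: NaOH (2 M aq, 4 equiv), 1,4-dioxane, 60 °C; then 1 M HCl
Reagents that add atoms: none
Why: Hydroxide-mediated S–O cleavage (saponification) of an aryl methanesulfonate, helped by the good dibromophenoxide leaving group; ring A carries its bromines meta to the ether carbon, so neither nucleophilic aromatic substitution nor a Smiles-type aryl migration between the oxygens is activated.

**Step 5**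
Reactants: 12 3,5-dibromo-2-(3,5-dibromo-2-methoxyphenoxy)phenol; 13 N-bromosuccinimide
Product: 14 2,3,5-tribromo-6-(3,5-dibromo-2-methoxyphenoxy)phenol
Conditions: NBS (1.05 equiv), i-Pr2NH (10 mol %), CH2Cl2, 0 °C → rt
Reagents that add atoms: N-bromosuccinimide, O=C1CCC(=O)N1Br
Why: Amine-mediated ortho-bromination of a phenol with N-bromosuccinimide, in which the N-bromoamine formed from diisopropylamine is hydrogen-bonded to the hydroxyl and should deliver bromine to the only free ortho carbon C5', while the para carbon C3' is shielded by the bromines at C2' and C4' and ring A, a dibrominated aryl methyl ether, is far less reactive.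

**Compound list**
1 | 2,2'-oxydiphenol | Oc1ccccc1Oc1ccccc1O | starting material
2 | methanesulfonyl chloride | CS(=O)(=O)Cl | starting material
3 | 2-(2-hydroxyphenoxy)phenyl methanesulfonate | CS(=O)(=O)Oc1ccccc1Oc1ccccc1O | intermediate
4 | bromine | BrBr | starting material
5 | trifluoroacetic anhydride | O=C(OC(=O)C(F)(F)F)C(F)(F)F | starting material
6 | 2-(3,5-dibromo-2-hydroxyphenoxy)phenyl methanesulfonate | CS(=O)(=O)Oc1ccccc1Oc1cc(Br)cc(Br)c1O | intermediate
7 | 2,4-dibromo-6-[2-(methanesulfonyloxy)phenoxy]phenyl trifluoroacetate | CS(=O)(=O)Oc1ccccc1Oc1cc(Br)cc(Br)c1OC(=O)C(F)(F)F | intermediate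
8 | 2,4-dibromo-6-[2,4-dibromo-6-(methanesulfonyloxy)phenoxy]phenyl trifluoroacetate | CS(=O)(=O)Oc1cc(Br)cc(Br)c1Oc1cc(Br)cc(Br)c1OC(=O)C(F)(F)F | intermediate
9 | 3,5-dibromo-2-(3,5-dibromo-2-hydroxyphenoxy)phenyl methanesulfonate | CS(=O)(=O)Oc1cc(Br)cc(Br)c1Oc1cc(Br)cc(Br)c1O | intermediate
10 | iodomethane | CI | starting material
11 | 3,5-dibromo-2-(3,5-dibromo-2-methoxyphenoxy)phenyl methanesulfonate | COc1c(Br)cc(Br)cc1Oc1c(Br)cc(Br)cc1OS(C)(=O)=O | intermediate
12 | 3,5-dibromo-2-(3,5-dibromo-2-methoxyphenoxy)phenol | COc1c(Br)cc(Br)cc1Oc1c(Br)cc(Br)cc1O | intermediate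
13 | N-bromosuccinimide | O=C1CCC(=O)N1Br | starting material
14 | 2,3,5-tribromo-6-(3,5-dibromo-2-methoxyphenoxy)phenol | COc1c(Br)cc(Br)cc1Oc1c(Br)cc(Br)c(Br)c1O | target

Total step count: 5. Longest linear sequence: 5 steps (1 → 3 → 9 → 11 → 12 → 14).

**Steps most likely to fail**

Step 2. What may go wrong: the trifluoroacetyl cap is shed under HBr and the iron salt, or the rate gap between the rings proves too small, so that the fourth bromine enters ring A at C5 while ring B stalls after its first bromine. The fallback sets out from 3 and comes back at 9, with the bromination split over isolated compounds. 3 is treated with only the first charge of bromine (2.05 equiv, CH2Cl2, 0 °C) and 6 is isolated. Tf2O and pyridine in CH2Cl2 at 0 °C then convert its ring A hydroxyl into a persistent, acid-proof and strongly electron-withdrawing sulfonate, 2,4-dibromo-6-[2-(methanesulfonyloxy)phenoxy]phenyl trifluoromethanesulfonate F1. Br2 with AlBr3 (or FeBr3) in ClCH2CH2Cl at 60 °C should brominate ring B alone at C4' and C2' to give 2,4-dibromo-6-[2,4-dibromo-6-(methanesulfonyloxy)phenoxy]phenyl trifluoromethanesulfonate F2. Aqueous Et4NOH in 1,4-dioxane at rt, which is expected to cleave an aryl triflate much faster than an aryl mesylate, returns 9.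

Step 5. What may go wrong: attack para to the hydroxyl at C3' competes with ortho attack at C5', or a second bromination follows. The fallback sets out from 12 and comes back at 14; the free hydroxyl is replaced as director by a covalently bound one. Me2NCOCl and K2CO3 in MeCN give 3,5-dibromo-2-(3,5-dibromo-2-methoxyphenoxy)phenyl dimethylcarbamate F3. Pd(OAc)2 (10 mol %), NBS and TsOH in ClCH2CH2Cl at 70 °C should effect carbamate-directed ortho C–H bromination, in which cyclopalladation by divalent palladium can only reach C5' because the other ortho carbon C1' carries the ether oxygen, to give 2,3,5-tribromo-6-(3,5-dibromo-2-methoxyphenoxy)phenyl dimethylcarbamate F4. NaOH in MeOH–H2O at 60 °C then cleaves the carbamate to 14.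

Step 1. What may go wrong: over-sulfonylation to the bis-mesylate alongside unreacted diol, so that the mono-selectivity of the desymmetrization stays low and throughput suffers. The fallback sets out from 2 and comes back at 3; the two oxygens are differentiated before the ether is made. 2 is used to mesylate commercial 2-iodophenol (Et3N, CH2Cl2, 0 °C) to 2-iodophenyl methanesulfonate F5. Ullmann-type C–O coupling with commercial 2-(benzyloxy)phenol (CuI, picolinic acid, K3PO4, DMSO, 80 °C) should give 2-[2-(benzyloxy)phenoxy]phenyl methanesulfonate F6. Hydrogenolysis of the benzyl ether (H2, Pd/C, EtOAc, rt) delivers 3.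

**Further compounds**
F1 | step 2 | 2,4-dibromo-6-[2-(methanesulfonyloxy)phenoxy]phenyl trifluoromethanesulfonate | CS(=O)(=O)Oc1ccccc1Oc1cc(Br)cc(Br)c1OS(=O)(=O)C(F)(F)F
F2 | step 2 | 2,4-dibromo-6-[2,4-dibromo-6-(methanesulfonyloxy)phenoxy]phenyl trifluoromethanesulfonate | CS(=O)(=O)Oc1cc(Br)cc(Br)c1Oc1cc(Br)cc(Br)c1OS(=O)(=O)C(F)(F)F
F3 | step 5 | 3,5-dibromo-2-(3,5-dibromo-2-methoxyphenoxy)phenyl dimethylcarbamate | COc1c(Br)cc(Br)cc1Oc1c(Br)cc(Br)cc1OC(=O)N(C)C
F4 | step 5 | 2,3,5-tribromo-6-(3,5-dibromo-2-methoxyphenoxy)phenyl dimethylcarbamate | COc1c(Br)cc(Br)cc1Oc1c(Br)cc(Br)c(Br)c1OC(=O)N(C)C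
F5 | step 1 | 2-iodophenyl methanesulfonate | CS(=O)(=O)Oc1ccccc1I
F6 | step 1 | 2-[2-(benzyloxy)phenoxy]phenyl methanesulfonate | CS(=O)(=O)Oc1ccccc1Oc1ccccc1OCc1ccccc1
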